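**Plan**

1. Retrosynthetic cuts (cyclohexane numbered C1 = spiro carbon, C2 = quaternary carbon, C3 = CH bearing the oxygenated isopropyl group, C4, C5 = CH2, C6 = CHMe): the C5–C6 bond and the spiro C1–O bond fall in one event; then the tropone–CH2 bond (β-keto ester alkylation), the seven-membered ring ([3+4] annulation of a furan with a vinylcarbenoid), and the two C–C bonds at C2 (lactone enolate alkylations).
2. Forward, terpenoid half: (S)-α-terpineol gives a γ-lactone (temporary ring that holds C3 and masks the tertiary alcohol); C2 is made quaternary; the lactone is opened to an ethyl ketone, then a (Z)-enol triflate, then allylic bromide 14. In parallel, furan 20 gives the oxa-bridged cycloheptenone β-keto ester 22, a masked hydroxytropone.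
3. Forward, union and end: 14 + 22 are joined; fluoride removes the activating ester and opens the oxa bridge; oxidation gives hydroxytropone 26; the key step closes the cyclohexane and, in the same event, the dihydrofuran; acetal/MOM hydrolysis and oxidation give the acid.
4. Stereochemistry: C3 comes from the chiral pool; C2 from anti-alkylation on the lactone; C6 and the spiro centre C1 are set in the key step (chair 6-endo transition state with the (E)-alkene, then axial C–O bond formation).
5. Enabling feature: the C6 carbon is the outer end of a trisubstituted alkene whose inner end, the future spiro carbon, lies between the quaternary carbon and a CH2 that carries the hydroxytropone. A radical at C5, four atoms away, can therefore close only 6-endo, and it leaves a tertiary radical/cation exactly 1,3 to the tropone oxygen.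

Key step: step 18

Remark: 22 is racemic and is joined to enantiopure 14, so 23–25 are mixtures at the ring centres of the oxa-bridged part; all of these centres become sp2 in 26. Hydroxytropones are drawn as one of two equivalent tautomers.

**Route**

Step 1
Reactants: 1 (S)-α-terpineol
Product: 3 (4S)-5,5-dimethyl-4-(3-oxobutyl)oxolan-2-one, via keto hydroxy acid 2 (not isolated)
Conditions: RuCl3 (2 mol%), NaIO4, EtOAc/MeCN/H2O, 25 °C; acidic work-up
Reagents that add atoms: sodium periodate, [Na+].[O-]I(=O)(=O)=O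
Why: Oxidative cleavage of the trisubstituted ring alkene by catalytic RuO4 should give a methyl ketone and a carboxylic acid without touching the stereocentre, and the γ-hydroxy acid 2 should close onto the tertiary alcohol on acidic work-up (alkene cleavage, lactonization).

Step 2
Reactants: 3 (4S)-5,5-dimethyl-4-(3-oxobutyl)oxolan-2-one
Product: 5 3-[(3S)-2,2-dimethyl-5-oxooxolan-3-yl]propanoic acid, via disodium hydroxy diacid salt 4 (not isolated)
Conditions: Br2, NaOH, H2O/dioxane, 0 °C; then HCl to pH 1, 25 °C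
Reagents that add atoms: sodium hydroxide, [Na+].[OH-]
Why: The haloform reaction should degrade the methyl ketone to the acid one carbon shorter, and the lactone, opened by the base to salt 4, should close again on acidification.

Step 3
Reactants: 5 3-[(3S)-2,2-dimethyl-5-oxooxolan-3-yl]propanoic acid
Product: 6 (4R)-4-(2-chloroethyl)-5,5-dimethyloxolan-2-one
Conditions: Pb(OAc)4, LiCl, benzene, 80 °C
Reagents that add atoms: lithium chloride, [Li+].[Cl-]
Why: Kochi halodecarboxylation should turn the primary acid, by way of the alkyl radical, into a primary chloride, an inert handle that survives enolate and organolithium chemistry until it is needed as radical precursor.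

Step 4
Reactants: 6 (4R)-4-(2-chloroethyl)-5,5-dimethyloxolan-2-one; 7 2-(2-bromoethyl)-1,3-dioxolane
Product: 8 (3S,4S)-4-(2-chloroethyl)-3-[2-(1,3-dioxolan-2-yl)ethyl]-5,5-dimethyloxolan-2-one
Conditions: LiN(iPr)2, THF, −78 °C; then 7, DMPU, −78 → −20 °C
Reagents that add atoms: none
Why: Alkylation of the lithium lactone enolate, the only enolizable position, with the primary bromide should install the acetal-masked propanoate chain trans to the ring substituent (lactone enolate alkylation; this centre is reset in step 5).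

Step 5
Reactants: 8 (3S,4S)-4-(2-chloroethyl)-3-[2-(1,3-dioxolan-2-yl)ethyl]-5,5-dimethyloxolan-2-one
Product: 9 (3R,4S)-4-(2-chloroethyl)-3-[2-(1,3-dioxolan-2-yl)ethyl]-3,5,5-trimethyloxolan-2-one
Conditions: LiN(iPr)2, THF, −78 °C; then MeI, DMPU, −78 → −40 °C
Reagents that add atoms: iodomethane, CI
Why: Methylation of the re-formed enolate should occur anti to the neighbouring 2-chloroethyl group, which sets the quaternary centre with methyl trans and the acetal chain cis to that group (diastereoselective enolate alkylation; the acetal chain has no acidic hydrogen to compete).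

Step 6
Reactants: 9 (3R,4S)-4-(2-chloroethyl)-3-[2-(1,3-dioxolan-2-yl)ethyl]-3,5,5-trimethyloxolan-2-one
Product: 10 (4R,5S)-5-(2-chloroethyl)-4-[2-(1,3-dioxolan-2-yl)ethyl]-6-hydroxy-4,6-dimethylheptan-3-one
Conditions: EtLi (1.1 equiv), THF, −78 °C; aqueous NH4Cl
Reagents that add atoms: ethyllithium, [Li]CC
Why: Ethyllithium should add once to the hindered, non-enolizable lactone carbonyl because the tetrahedral adduct is stable at −78 °C, and work-up should give the ethyl ketone with the tertiary alcohol set free (organolithium mono-addition to a lactone).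

Step 7
Reactants: 10 (4R,5S)-5-(2-chloroethyl)-4-[2-(1,3-dioxolan-2-yl)ethyl]-6-hydroxy-4,6-dimethylheptan-3-one
Product: 11 (4R,5S)-5-(2-chloroethyl)-4-[2-(1,3-dioxolan-2-yl)ethyl]-6-(methoxymethoxy)-4,6-dimethylheptan-3-one
Conditions: MOMCl, iPr2NEt, Bu4NI (cat.), CH2Cl2, 40 °C
Reagents that add atoms: chloromethyl methyl ether, COCCl
Why: Methoxymethylation under basic conditions leaves acetal and ketone alone and masks the tertiary hydroxyl so that it can attack neither the allylic bromide nor the cation formed later (MOM ether formation).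

Step 8
Reactants: 11 (4R,5S)-5-(2-chloroethyl)-4-[2-(1,3-dioxolan-2-yl)ethyl]-6-(methoxymethoxy)-4,6-dimethylheptan-3-one
Product: 12 (2Z,4R,5S)-5-(2-chloroethyl)-4-[2-(1,3-dioxolan-2-yl)ethyl]-6-(methoxymethoxy)-4,6-dimethylhept-2-en-3-yl trifluoromethanesulfonate
Conditions: KN(SiMe3)2, THF, −78 °C; then PhNTf2, −78 → −40 °C
Reagents that add atoms: N-phenylbis(trifluoromethanesulfonimide), O=S(=O)(N(c1ccccc1)S(=O)(=O)C(F)(F)F)C(F)(F)F
Why: The ketone can enolize only toward its CH2, and a tert-alkyl ethyl ketone gives the (Z)-enolate, so trapping at −78 °C should give the (Z)-enol triflate (methyl cis to oxygen, trans to the quaternary carbon) before the enolate can attack the chloride (kinetic enolate triflation).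

Step 9
Reactants: 12 (2Z,4R,5S)-5-(2-chloroethyl)-4-[2-(1,3-dioxolan-2-yl)ethyl]-6-(methoxymethoxy)-4,6-dimethylhept-2-en-3-yl trifluoromethanesulfonate
Product: 13 (2Z)-2-[(3R,4S)-6-chloro-1-(1,3-dioxolan-2-yl)-4-[2-(methoxymethoxy)propan-2-yl]-3-methylhexan-3-yl]but-2-en-1-ol
Conditions: Bu3SnCH2OH, Pd(PPh3)4 (5 mol%), LiCl, 1,4-dioxane, 90 °C
Reagents that add atoms: (tributylstannyl)methanol, CCCC[Sn](CCCC)(CCCC)CO
Why: Stille coupling of the alkenyl triflate should replace OTf by CH2OH with retention, which fixes the trisubstituted alkene with its methyl group cis to the new CH2 (cross-coupling at zerovalent palladium).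

Step 10
Reactants: 13 (2Z)-2-[(3R,4S)-6-chloro-1-(1,3-dioxolan-2-yl)-4-[2-(methoxymethoxy)propan-2-yl]-3-methylhexan-3-yl]but-2-en-1-ol
Product: 14 2-[(3R,4S)-3-[(2Z)-1-bromobut-2-en-2-yl]-6-chloro-4-[2-(methoxymethoxy)propan-2-yl]-3-methylhexyl]-1,3-dioxolane
Conditions: CBr4, PPh3, 2,6-lutidine (cat.), CH2Cl2, −20 → 0 °C
Reagents that add atoms: tetrabromomethane, BrC(Br)(Br)Br
Why: The Appel reaction should convert the primary allylic alcohol to the bromide under nearly neutral conditions that spare the acetal, the MOM ether and the alkene geometry.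

Step 11
Reactants: 15 methyl 3-oxopentanoate; 16 2-(trimethylsilyl)ethanol
Product: 17 2-(trimethylsilyl)ethyl 3-oxopentanoate
Conditions: DMAP (10 mol%), toluene, 110 °C, removal of MeOH
Reagents that add atoms: none
Why: DMAP-catalysed transesterification of the β-keto ester by way of the acylketene should exchange methyl for the fluoride-labile 2-(trimethylsilyl)ethyl group.

Step 12
Reactants: 17 2-(trimethylsilyl)ethyl 3-oxopentanoate
Product: 18 2-(trimethylsilyl)ethyl 2-diazo-3-oxopentanoate
Conditions: 4-acetamidobenzenesulfonyl azide, Et3N, MeCN, 0 → 25 °C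
Reagents that add atoms: 4-acetamidobenzenesulfonyl azide, CC(=O)Nc1ccc(cc1)S(=O)(=O)N=[N+]=[N-]
Why: Regitz diazo transfer to the active methylene should give the 2-diazo-3-oxo ester.

Step 13
Reactants: 18 2-(trimethylsilyl)ethyl 2-diazo-3-oxopentanoate
Product: 19 2-(trimethylsilyl)ethyl (3Z)-3-[(tert-butyldimethylsilyl)oxy]-2-diazopent-3-enoate
Conditions: TBSOTf, Et3N, CH2Cl2, 0 °C
Reagents that add atoms: tert-butyldimethylsilyl trifluoromethanesulfonate, CC(C)(C)[Si](C)(C)OS(=O)(=O)C(F)(F)F
Why: Soft enolization of the ketone should give the (Z)-silyl enol ether, a siloxyvinyl diazoacetate that is the precursor of a donor/acceptor rhodium carbenoid.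

Step 14
Reactants: 19 2-(trimethylsilyl)ethyl (3Z)-3-[(tert-butyldimethylsilyl)oxy]-2-diazopent-3-enoate; 20 methyl 4-methylfuran-3-carboxylate
Product: 22 6-methyl 2-[2-(trimethylsilyl)ethyl] 4,7-dimethyl-3-oxo-8-oxabicyclo[3.2.1]oct-6-ene-2,6-dicarboxylate (racemic), via bicyclic silyl enol ether 21 (not isolated)
Conditions: Rh2(O2CCMe3)4 (1 mol%), 20 (3 equiv), hexanes, 69 °C; then 1 M HCl, THF, 25 °C
Reagents that add atoms: none
Why: The rhodium vinylcarbenoid should cyclopropanate the electron-rich 4,5-bond of the furan (the 2,3-bond is deactivated by the ester) and the cis-divinylcyclopropane should undergo Cope rearrangement, so that the carbenoid carbon ends next to the bridgehead that neighbours the methyl-bearing alkene carbon, after which mild acid hydrolyses the silyl enol ether (tandem cyclopropanation/Cope [3+4] annulation).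

Step 15
Reactants: 14 2-[(3R,4S)-3-[(2Z)-1-bromobut-2-en-2-yl]-6-chloro-4-[2-(methoxymethoxy)propan-2-yl]-3-methylhexyl]-1,3-dioxolane; 22 6-methyl 2-[2-(trimethylsilyl)ethyl] 4,7-dimethyl-3-oxo-8-oxabicyclo[3.2.1]oct-6-ene-2,6-dicarboxylate
Product: 23 6-methyl 2-[2-(trimethylsilyl)ethyl] 2-{(2E)-2-[(3R,4S)-6-chloro-1-(1,3-dioxolan-2-yl)-4-[2-(methoxymethoxy)propan-2-yl]-3-methylhexan-3-yl]but-2-en-1-yl}-4,7-dimethyl-3-oxo-8-oxabicyclo[3.2.1]oct-6-ene-2,6-dicarboxylate
Conditions: Cs2CO3, DMF, 25 °C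
Reagents that add atoms: none
Why: The β-keto ester should be alkylated at its doubly activated carbon by the allylic bromide (SN2) far faster than by the primary chloride, which joins the two halves at the future tropone carbon and makes that carbon quaternary (β-keto ester C-alkylation).

Step 16
Reactants: 23 the alkylated bridged β-keto ester
Product: 25 methyl 4-{(2E)-2-[(3R,4S)-6-chloro-1-(1,3-dioxolan-2-yl)-4-[2-(methoxymethoxy)propan-2-yl]-3-methylhexan-3-yl]but-2-en-1-yl}-7-hydroxy-2,6-dimethyl-5-oxocyclohepta-1,3-diene-1-carboxylate, via tetrabutylammonium carboxylate 24 (not isolated)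
Conditions: Bu4NF (2 equiv), THF, 0 → 25 °C; pH 7 buffer
Reagents that add atoms: none
Why: Fluoride removes the 2-(trimethylsilyl)ethyl group, the naked β-keto carboxylate 24 loses CO2 to give the enolate regiospecifically at the alkylated carbon, and this enolate should expel the bridging oxygen from the adjacent bridgehead (E1cB, retro-oxa-Michael), which leaves the hydroxyl on the other bridgehead at a temperature too low for dehydration.

Step 17
Reactants: 25 the ring-opened hydroxy dienone
Product: 26 methyl 4-{(2E)-2-[(3R,4S)-6-chloro-1-(1,3-dioxolan-2-yl)-4-[2-(methoxymethoxy)propan-2-yl]-3-methylhexan-3-yl]but-2-en-1-yl}-5-hydroxy-2,6-dimethyl-7-oxocyclohepta-1,3,5-triene-1-carboxylate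
Conditions: Dess–Martin periodinane, NaHCO3, CH2Cl2, 0 → 25 °C
Reagents that add atoms: none
Why: Dess–Martin oxidation of the secondary alcohol gives a 2-methyl-1,3-diketone flanked by two ring alkenes, which should enolize at once to the 3-hydroxytropone, while the bicarbonate buffer protects the acid-sensitive alkene and acetals.

Step 18
Reactants: 26 the hydroxytropone chloride
Product: 28 methyl (1S,2R,3S,6S)-2-[2-(1,3-dioxolan-2-yl)ethyl]-3-[2-(methoxymethoxy)propan-2-yl]-2,5',6,8'-tetramethyl-7'-oxo-3'H,7'H-spiro[cyclohexane-1,2'-cyclohepta[b]furan]-6'-carboxylate, via primary iodide 27 (not isolated)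
Conditions: NaI, acetone, 56 °C; filter, evaporate; then fac-Ir(ppy)3 (2 mol%), 2,6-lutidine, MeCN, 450 nm LEDs, 25 °C
Reagents that add atoms: none
Why: Proposed new method: the excited state of fac-Ir(ppy)3 (trivalent iridium) should reduce the C–I bond of 27 to a primary radical, which adds 6-endo-trig to the CHMe carbon of the (E)-alkene and so closes the cyclohexane at its C5–C6 bond; the tertiary radical left at the future spiro carbon is oxidized by the tetravalent iridium formed in the first event, and the cation is captured by the hydroxytropone oxygen, which closes the dihydrofuran (closure of the 5-exo type onto the cationic carbon) while 2,6-lutidine takes up HI. The closest known reaction types are visible-light radical cyclizations of unactivated alkyl iodides with this catalyst, photoredox atom-transfer additions that end by radical-polar crossover with capture of the cation by a tethered OH or CO2H group, and the 6-endo radical closures onto trisubstituted alkenes of polyene cyclizations, but a redox-neutral cascade from an unactivated iodide that ends in a spiro ether on a hydroxytropone has not been shown. The CHMe centre is set in a chair transition state that keeps the MOM-oxyisopropyl group and the acetal chain equatorial and the quaternary methyl axial, so the alkene methyl, which is trans to the quaternary carbon, becomes equatorial. The spiro centre is set by axial C–O bond formation on the cyclohexyl cation anti to that axial methyl, the course known from acid-induced spiro ether formation of cyclohexenylmethyl phenols. The step needs 6-endo over 5-exo attack, which is secured by the fully substituted inner alkene carbon next to the quaternary centre and by the tertiary radical that only the 6-endo mode gives, and it needs the tropone oxygen to be the only nucleophile at hand, which is why the alcohol and the acid are masked as MOM ether and acetal.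

Step 19
Reactants: 28 the spiro ether
Product: 30 3-[(1S,2R,3S,6S)-3-(2-hydroxypropan-2-yl)-6'-(methoxycarbonyl)-2,5',6,8'-tetramethyl-7'-oxo-3'H,7'H-spiro[cyclohexane-1,2'-cyclohepta[b]furan]-2-yl]propanoic acid, via hydroxy aldehyde 29 (not isolated)
Conditions: 3 M HCl, THF, 40 °C; then NaClO2, 2-methyl-2-butene, tBuOH/H2O, pH 3–4, 25 °C
Reagents that add atoms: water, O; sodium chlorite, [Na+].[O-]Cl=O
Why: Aqueous acid should hydrolyse the dioxolane and the MOM ether without opening the spiro ether, and Pinnick oxidation of aldehyde 29 with a hypochlorite scavenger should give the acid without touching the tertiary alcohol, the tropone or any stereocentre.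

**Compound list**

1 | (S)-α-terpineol, 2-[(1S)-4-methylcyclohex-3-en-1-yl]propan-2-ol | CC1=CC[C@H](CC1)C(C)(C)O | starting material
2 | (3S)-3-(2-hydroxypropan-2-yl)-6-oxoheptanoic acid | CC(=O)CC[C@@H](CC(=O)O)C(C)(C)O | intermediate
3 | (4S)-5,5-dimethyl-4-(3-oxobutyl)oxolan-2-one | CC(=O)CC[C@H]1CC(=O)OC1(C)C | intermediate
4 | disodium (3S)-3-(2-hydroxypropan-2-yl)hexanedioate | [Na+].[Na+].[O-]C(=O)CC[C@@H](CC(=O)[O-])C(C)(C)O | intermediate
5 | 3-[(3S)-2,2-dimethyl-5-oxooxolan-3-yl]propanoic acid | OC(=O)CC[C@H]1CC(=O)OC1(C)C | intermediate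
6 | (4R)-4-(2-chloroethyl)-5,5-dimethyloxolan-2-one | ClCC[C@H]1CC(=O)OC1(C)C | intermediate
7 | 2-(2-bromoethyl)-1,3-dioxolane | BrCCC1OCCO1 | starting material
8 | (3S,4S)-4-(2-chloroethyl)-3-[2-(1,3-dioxolan-2-yl)ethyl]-5,5-dimethyloxolan-2-one | ClCC[C@@H]1C(C)(C)OC(=O)[C@H]1CCC2OCCO2 | intermediate
9 | (3R,4S)-4-(2-chloroethyl)-3-[2-(1,3-dioxolan-2-yl)ethyl]-3,5,5-trimethyloxolan-2-one | ClCC[C@@H]1C(C)(C)OC(=O)[C@]1(C)CCC2OCCO2 | intermediate
10 | (4R,5S)-5-(2-chloroethyl)-4-[2-(1,3-dioxolan-2-yl)ethyl]-6-hydroxy-4,6-dimethylheptan-3-one | CCC(=O)[C@](C)(CCC1OCCO1)[C@H](CCCl)C(C)(C)O | intermediate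
11 | (4R,5S)-5-(2-chloroethyl)-4-[2-(1,3-dioxolan-2-yl)ethyl]-6-(methoxymethoxy)-4,6-dimethylheptan-3-one | CCC(=O)[C@](C)(CCC1OCCO1)[C@H](CCCl)C(C)(C)OCOC | intermediate
12 | (2Z,4R,5S)-5-(2-chloroethyl)-4-[2-(1,3-dioxolan-2-yl)ethyl]-6-(methoxymethoxy)-4,6-dimethylhept-2-en-3-yl trifluoromethanesulfonate | FC(F)(F)S(=O)(=O)O/C(=C\C)[C@](C)(CCC1OCCO1)[C@H](CCCl)C(C)(C)OCOC | intermediate
13 | (2Z)-2-[(3R,4S)-6-chloro-1-(1,3-dioxolan-2-yl)-4-[2-(methoxymethoxy)propan-2-yl]-3-methylhexan-3-yl]but-2-en-1-ol | OC/C(=C\C)[C@](C)(CCC1OCCO1)[C@H](CCCl)C(C)(C)OCOC | intermediate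
14 | 2-[(3R,4S)-3-[(2Z)-1-bromobut-2-en-2-yl]-6-chloro-4-[2-(methoxymethoxy)propan-2-yl]-3-methylhexyl]-1,3-dioxolane | BrC/C(=C\C)[C@](C)(CCC1OCCO1)[C@H](CCCl)C(C)(C)OCOC | intermediate
15 | methyl 3-oxopentanoate | CCC(=O)CC(=O)OC | starting material
16 | 2-(trimethylsilyl)ethanol | OCC[Si](C)(C)C | starting material
17 | 2-(trimethylsilyl)ethyl 3-oxopentanoate | CCC(=O)CC(=O)OCC[Si](C)(C)C | intermediate
18 | 2-(trimethylsilyl)ethyl 2-diazo-3-oxopentanoate | CCC(=O)C(=[N+]=[N-])C(=O)OCC[Si](C)(C)C | intermediate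
19 | 2-(trimethylsilyl)ethyl (3Z)-3-[(tert-butyldimethylsilyl)oxy]-2-diazopent-3-enoate | C/C=C(\O[Si](C)(C)C(C)(C)C)C(=[N+]=[N-])C(=O)OCC[Si](C)(C)C | intermediate
20 | methyl 4-methylfuran-3-carboxylate | COC(=O)c1cocc1C | starting material
21 | 6-methyl 2-[2-(trimethylsilyl)ethyl] 3-[(tert-butyldimethylsilyl)oxy]-4,7-dimethyl-8-oxabicyclo[3.2.1]octa-2,6-diene-2,6-dicarboxylate (racemic) | CC1C(O[Si](C)(C)C(C)(C)C)=C(C(=O)OCC[Si](C)(C)C)C2OC1C(C(=O)OC)=C2C | intermediate
22 | 6-methyl 2-[2-(trimethylsilyl)ethyl] 4,7-dimethyl-3-oxo-8-oxabicyclo[3.2.1]oct-6-ene-2,6-dicarboxylate (racemic, epimers at C2 and C4) | CC1C(=O)C(C(=O)OCC[Si](C)(C)C)C2OC1C(C(=O)OC)=C2C | intermediate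
23 | 6-methyl 2-[2-(trimethylsilyl)ethyl] 2-{(2E)-2-[(3R,4S)-6-chloro-1-(1,3-dioxolan-2-yl)-4-[2-(methoxymethoxy)propan-2-yl]-3-methylhexan-3-yl]but-2-en-1-yl}-4,7-dimethyl-3-oxo-8-oxabicyclo[3.2.1]oct-6-ene-2,6-dicarboxylate (mixture at the bicyclic centres) | CC1C(=O)C(C/C(=C\C)[C@](C)(CCC3OCCO3)[C@H](CCCl)C(C)(C)OCOC)(C(=O)OCC[Si](C)(C)C)C2OC1C(C(=O)OC)=C2C | intermediate
24 | tetrabutylammonium salt of the 2-carboxylate of 23 | CCCC[N+](CCCC)(CCCC)CCCC.CC1C(=O)C(C/C(=C\C)[C@](C)(CCC3OCCO3)[C@H](CCCl)C(C)(C)OCOC)(C([O-])=O)C2OC1C(C(=O)OC)=C2C | intermediate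
25 | methyl 4-{(2E)-2-[(3R,4S)-6-chloro-1-(1,3-dioxolan-2-yl)-4-[2-(methoxymethoxy)propan-2-yl]-3-methylhexan-3-yl]but-2-en-1-yl}-7-hydroxy-2,6-dimethyl-5-oxocyclohepta-1,3-diene-1-carboxylate (mixture at C6 and C7) | CC1C(O)C(C(=O)OC)=C(C)C=C(C/C(=C\C)[C@](C)(CCC2OCCO2)[C@H](CCCl)C(C)(C)OCOC)C1=O | intermediate
26 | methyl 4-{(2E)-2-[(3R,4S)-6-chloro-1-(1,3-dioxolan-2-yl)-4-[2-(methoxymethoxy)propan-2-yl]-3-methylhexan-3-yl]but-2-en-1-yl}-5-hydroxy-2,6-dimethyl-7-oxocyclohepta-1,3,5-triene-1-carboxylate | COC(=O)c1c(C)cc(C/C(=C\C)[C@](C)(CCC2OCCO2)[C@H](CCCl)C(C)(C)OCOC)c(O)c(C)c1=O | intermediate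
27 | methyl 4-{(2E)-2-[(3R,4S)-1-(1,3-dioxolan-2-yl)-6-iodo-4-[2-(methoxymethoxy)propan-2-yl]-3-methylhexan-3-yl]but-2-en-1-yl}-5-hydroxy-2,6-dimethyl-7-oxocyclohepta-1,3,5-triene-1-carboxylate | COC(=O)c1c(C)cc(C/C(=C\C)[C@](C)(CCC2OCCO2)[C@H](CCI)C(C)(C)OCOC)c(O)c(C)c1=O | intermediate
28 | methyl (1S,2R,3S,6S)-2-[2-(1,3-dioxolan-2-yl)ethyl]-3-[2-(methoxymethoxy)propan-2-yl]-2,5',6,8'-tetramethyl-7'-oxo-3'H,7'H-spiro[cyclohexane-1,2'-cyclohepta[b]furan]-6'-carboxylate | COC(=O)c1c(C)cc2c(c(C)c1=O)O[C@@]1(C2)[C@@H](C)CC[C@H](C(C)(C)OCOC)[C@@]1(C)CCC3OCCO3 | intermediate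
29 | methyl (1S,2R,3S,6S)-3-(2-hydroxypropan-2-yl)-2,5',6,8'-tetramethyl-7'-oxo-2-(3-oxopropyl)-3'H,7'H-spiro[cyclohexane-1,2'-cyclohepta[b]furan]-6'-carboxylate | COC(=O)c1c(C)cc2c(c(C)c1=O)O[C@@]1(C2)[C@@H](C)CC[C@H](C(C)(C)O)[C@@]1(C)CCC=O | intermediate
30 | 3-[(1S,2R,3S,6S)-3-(2-hydroxypropan-2-yl)-6'-(methoxycarbonyl)-2,5',6,8'-tetramethyl-7'-oxo-3'H,7'H-spiro[cyclohexane-1,2'-cyclohepta[b]furan]-2-yl]propanoic acid | COC(=O)c1c(C)cc2c(c(C)c1=O)O[C@@]1(C2)[C@@H](C)CC[C@H](C(C)(C)O)[C@@]1(C)CCC(=O)O | target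

**Step count and risks**

Total: 19 steps. Longest linear sequence: 15 steps (steps 1–10 and 15–19).

Steps most likely to fail:

1. Step 18 (proposed new method). The primary radical may abstract hydrogen from the allylic CH2 (1,6-transfer) or be reduced before it cyclizes, the excited catalyst may pass its energy to the tropone, or the tertiary radical may not be oxidized and captured. Fallback with known chemistry, in which the same ring bond is closed by a polar reaction before the tropone is in place: it sets out from 11. Finkelstein exchange (NaI, acetone) should give (4R,5S)-4-[2-(1,3-dioxolan-2-yl)ethyl]-5-(2-iodoethyl)-6-(methoxymethoxy)-4,6-dimethylheptan-3-one F1. Its potassium enolate (KN(SiMe3)2, THF, −78 → 0 °C) should close the ring by intramolecular alkylation to (2R,3S,6S)-2-[2-(1,3-dioxolan-2-yl)ethyl]-3-[2-(methoxymethoxy)propan-2-yl]-2,6-dimethylcyclohexan-1-one F2. Triflation as in step 8 should give (5S,6R)-6-[2-(1,3-dioxolan-2-yl)ethyl]-5-[2-(methoxymethoxy)propan-2-yl]-2,6-dimethylcyclohex-1-en-1-yl trifluoromethanesulfonate F3, Stille hydroxymethylation as in step 9 [(5S,6R)-6-[2-(1,3-dioxolan-2-yl)ethyl]-5-[2-(methoxymethoxy)propan-2-yl]-2,6-dimethylcyclohex-1-en-1-yl]methanol F4, and the Appel reaction (5S,6R)-1-(bromomethyl)-6-[2-(1,3-dioxolan-2-yl)ethyl]-5-[2-(methoxymethoxy)propan-2-yl]-2,6-dimethylcyclohex-1-ene F5. Alkylation of 22 as in step 15 should give the bridged keto diester F6, fluoride treatment as in step 16 the ring-opened hydroxy dienone F7, and Dess–Martin oxidation the hydroxytropone with a tetrasubstituted cyclohexene F8. Amberlyst 15 in CH2Cl2 should then protonate the alkene and close the spiro ether by trans-diaxial addition (methyl equatorial, oxygen axial), and the route is rejoined at 28.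

2. Step 16. The enolate formed on decarboxylation may be protonated before it opens the bridge, after which a base-induced opening has no regiocontrol; or the β-hydroxy ketone may lose water to a tropone that lacks the second oxygen. Fallback, in which the enolate is made reductively at low temperature: it sets out from 23. Bu4NF at 0 °C followed by N-bromosuccinimide in the same flask should give, by decarboxylative bromination of carboxylate 24, methyl 2-bromo-2-{(2E)-2-[(3R,4S)-6-chloro-1-(1,3-dioxolan-2-yl)-4-[2-(methoxymethoxy)propan-2-yl]-3-methylhexan-3-yl]but-2-en-1-yl}-4,7-dimethyl-3-oxo-8-oxabicyclo[3.2.1]oct-6-ene-6-carboxylate F9. SmI2 in THF at −78 °C should reduce the α-bromo ketone to the samarium enolate, which expels the β-oxygen (reductive β-elimination), and a cold quench returns the route at 25.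

3. Step 15. The enolate may be alkylated on oxygen, or the oxa bridge may open from the enolate (retro-oxa-Michael) so that the alkoxide is alkylated; substitution at the hindered carbon may also be slow. Fallback, a neutral allylation through a palladium allyl complex: it sets out from 13. Methyl chloroformate and pyridine should give (2Z)-2-[(3R,4S)-6-chloro-1-(1,3-dioxolan-2-yl)-4-[2-(methoxymethoxy)propan-2-yl]-3-methylhexan-3-yl]but-2-en-1-yl methyl carbonate F10. With Pd(PPh3)4 in THF at 25 °C (Tsuji–Trost allylation, no added base) 22 should attack the CH2 end of the 2-substituted allyl complex, whose methyl group stays anti, and the route is rejoined at 23.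

**Further compounds**

F1 | step 18 | (4R,5S)-4-[2-(1,3-dioxolan-2-yl)ethyl]-5-(2-iodoethyl)-6-(methoxymethoxy)-4,6-dimethylheptan-3-one | CCC(=O)[C@](C)(CCC1OCCO1)[C@H](CCI)C(C)(C)OCOC
F2 | step 18 | (2R,3S,6S)-2-[2-(1,3-dioxolan-2-yl)ethyl]-3-[2-(methoxymethoxy)propan-2-yl]-2,6-dimethylcyclohexan-1-one | O=C1[C@@H](C)CC[C@H](C(C)(C)OCOC)[C@@]1(C)CCC2OCCO2
F3 | step 18 | (5S,6R)-6-[2-(1,3-dioxolan-2-yl)ethyl]-5-[2-(methoxymethoxy)propan-2-yl]-2,6-dimethylcyclohex-1-en-1-yl trifluoromethanesulfonate | FC(F)(F)S(=O)(=O)OC1=C(C)CC[C@H](C(C)(C)OCOC)[C@@]1(C)CCC2OCCO2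
F4 | step 18 | [(5S,6R)-6-[2-(1,3-dioxolan-2-yl)ethyl]-5-[2-(methoxymethoxy)propan-2-yl]-2,6-dimethylcyclohex-1-en-1-yl]methanol | OCC1=C(C)CC[C@H](C(C)(C)OCOC)[C@@]1(C)CCC2OCCO2
F5 | step 18 | (5S,6R)-1-(bromomethyl)-6-[2-(1,3-dioxolan-2-yl)ethyl]-5-[2-(methoxymethoxy)propan-2-yl]-2,6-dimethylcyclohex-1-ene | BrCC1=C(C)CC[C@H](C(C)(C)OCOC)[C@@]1(C)CCC2OCCO2
F6 | step 18 | 6-methyl 2-[2-(trimethylsilyl)ethyl] 2-{[(5S,6R)-6-[2-(1,3-dioxolan-2-yl)ethyl]-5-[2-(methoxymethoxy)propan-2-yl]-2,6-dimethylcyclohex-1-en-1-yl]methyl}-4,7-dimethyl-3-oxo-8-oxabicyclo[3.2.1]oct-6-ene-2,6-dicarboxylate | CC1C(=O)C(CC2=C(C)CC[C@H](C(C)(C)OCOC)[C@@]2(C)CCC3OCCO3)(C(=O)OCC[Si](C)(C)C)C4OC1C(C(=O)OC)=C4C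
F7 | step 18 | methyl 4-{[(5S,6R)-6-[2-(1,3-dioxolan-2-yl)ethyl]-5-[2-(methoxymethoxy)propan-2-yl]-2,6-dimethylcyclohex-1-en-1-yl]methyl}-7-hydroxy-2,6-dimethyl-5-oxocyclohepta-1,3-diene-1-carboxylate | CC1C(O)C(C(=O)OC)=C(C)C=C(CC2=C(C)CC[C@H](C(C)(C)OCOC)[C@@]2(C)CCC3OCCO3)C1=O
F8 | step 18 | methyl 4-{[(5S,6R)-6-[2-(1,3-dioxolan-2-yl)ethyl]-5-[2-(methoxymethoxy)propan-2-yl]-2,6-dimethylcyclohex-1-en-1-yl]methyl}-5-hydroxy-2,6-dimethyl-7-oxocyclohepta-1,3,5-triene-1-carboxylate | COC(=O)c1c(C)cc(CC2=C(C)CC[C@H](C(C)(C)OCOC)[C@@]2(C)CCC3OCCO3)c(O)c(C)c1=O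
F9 | step 16 | methyl 2-bromo-2-{(2E)-2-[(3R,4S)-6-chloro-1-(1,3-dioxolan-2-yl)-4-[2-(methoxymethoxy)propan-2-yl]-3-methylhexan-3-yl]but-2-en-1-yl}-4,7-dimethyl-3-oxo-8-oxabicyclo[3.2.1]oct-6-ene-6-carboxylate | CC1C(=O)C(Br)(C/C(=C\C)[C@](C)(CCC3OCCO3)[C@H](CCCl)C(C)(C)OCOC)C2OC1C(C(=O)OC)=C2C
F10 | step 15 | (2Z)-2-[(3R,4S)-6-chloro-1-(1,3-dioxolan-2-yl)-4-[2-(methoxymethoxy)propan-2-yl]-3-methylhexan-3-yl]but-2-en-1-yl methyl carbonate | COC(=O)OC/C(=C\C)[C@](C)(CCC1OCCO1)[C@H](CCCl)C(C)(C)OCOC
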